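The nine-membered carbocycle is closed between C6 and C7 by an intramolecular B-alkyl Suzuki–Miyaura coupling. The feature exploited is that the cis C7–C8 epoxide of the cyclononane ring (C4a, C5–C11, C11a) masks a Z-trisubstituted C7=C8 alkene directly next to the C6 methylene. A C4a vinyl group (C5=C6) and a preformed (Z)-C7 iodoalkene therefore suffice: 9-BBN puts boron on C6 and palladium joins C6 to C7 with retention, giving ring and alkene geometry in one operation. The precursor is the all-trans 2-alkoxy-4-vinyl-dihydropyran ester 14 carrying a C11 dioxolane with the (Z)-iodopentenyl chain and, for acid-free unmasking later, a p-methoxybenzyl acetal at C1.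

Key step: step 10

Remarks
- Numbering (cyclonona[c]pyran): C1 acetal carbon, O2, C3=C4 enol ether, C4a and C11a ring fusion, C5–C11 the rest of the nine-membered ring, C12 the side-chain carbinol, C13–C15 the side chain.
- Target check: the epoxide carries C6 and C9 on the same side (cis, from a Z alkene), H-4a and H-11a are trans, and the C1 acetate is trans to C11. The descriptors are 1R,4aS,7S,8R,11aR,12S, and precursor, product and target agree at C1, C4a and C11a.
- Design choices: C1 carries a p-methoxybenzyl (PMB) acetal, removable with DDQ, because acid cannot be used once the epoxide is present. The Z-iodoalkene geometry is fixed in step 1.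
- C11a is configurationally labile until step 6 and is set thermodynamically in step 9. C1 is reset in step 16.
- Assumption: the sense of induction in steps 5, 13 and 17 follows the usual models for these reagents; in each case the antipodal ligand, ketone or borane is available should it have to be reversed.

Step 1
Reactants: 1 but-2-yn-1-ol
Product: 2 (Z)-3-iodobut-2-en-1-ol
Conditions: NaAlH2(OCH2CH2OMe)2, Et2O, 0 °C → rt; then I2, THF, −78 °C
Reagents that add atoms: iodine, [I][I]
Why: Hydroalumination–iodination of a propargylic alcohol: hydride adds trans through the alkoxide-bound aluminate, aluminium ends on C3 in a five-membered chelate, and iodinolysis with retention places iodine cis to CH2OH (Z).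

Step 2
Reactants: 2 (Z)-3-iodobut-2-en-1-ol
Product: 3 (Z)-1-bromo-3-iodobut-2-ene
Conditions: CBr4, PPh3, CH2Cl2, 0 °C
Reagents that add atoms: carbon tetrabromide, BrC(Br)(Br)Br
Why: Appel bromination of the primary allylic alcohol under neutral conditions should leave the iodoalkene geometry untouched.

Step 3
Reactants: 4 methyl acetoacetate; 3 (Z)-1-bromo-3-iodobut-2-ene
Product: 5 methyl (Z)-7-iodo-3-oxooct-6-enoate
Conditions: NaH then n-BuLi, THF, 0 °C; 3, 0 °C → rt; aq. HCl
Reagents that add atoms: none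
Why: Weiler dianion alkylation: the γ-carbon of the acetoacetate dianion is the more nucleophilic site and displaces the allylic bromide by SN2, while the vinyl iodide is inert to the stabilised dianion.

Step 4
Reactants: 6 methyl but-3-enoate; 7 allyl methyl carbonate
Product: 8 methyl (E)-5-[(methoxycarbonyl)oxy]pent-3-enoate
Conditions: second-generation Grubbs catalyst (2 mol %), 1,4-benzoquinone (10 mol %), 7 (4 equiv), CH2Cl2, 40 °C
Reagents that add atoms: none
Why: Olefin cross-metathesis of two unhindered terminal alkenes with the carbonate in excess should give mainly the E alkene (Z isomer removed by chromatography), with benzoquinone suppressing isomerisation of the β,γ-unsaturated ester.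

Step 5
Reactants: 5 methyl (Z)-7-iodo-3-oxooct-6-enoate; 8 methyl (E)-5-[(methoxycarbonyl)oxy]pent-3-enoate
Product: 9 dimethyl (3S)-2-[(4Z)-5-iodohex-4-enoyl]-3-vinylpentanedioate (C2 epimers)
Conditions: [Ir(cod)Cl]2 (2 mol %), (Ra,R,R)-O,O′-(1,1′-binaphthalene-2,2′-diyl) N,N-bis(1-phenylethyl)phosphoramidite (4 mol %), TBD (8 mol %), THF, rt
Reagents that add atoms: none
Why: Iridium-catalysed asymmetric allylic alkylation (Tsuji–Trost type): the cyclometalated iridium–phosphoramidite complex ionises the carbonate and the β-keto ester enolate attacks the substituted allyl terminus, giving the branched product and setting C4a (S) under ligand control, with methoxide from the leaving group as the only base.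

Step 6
Reactants: 9 dimethyl (3S)-2-[(4Z)-5-iodohex-4-enoyl]-3-vinylpentanedioate
Product: 10 dimethyl (3S)-2-{2-[(3Z)-4-iodopent-3-en-1-yl]-1,3-dioxolan-2-yl}-3-vinylpentanedioate (C2 epimers)
Conditions: Me3SiOCH2CH2OSiMe3, TMSOTf (10 mol %), CH2Cl2, −78 → −20 °C; pyridine
Reagents that add atoms: 1,2-bis(trimethylsilyloxy)ethane, C[Si](C)(C)OCCO[Si](C)(C)C
Why: Noyori ketalization under aprotic silyl-transfer catalysis converts hindered ketones at low temperature and tolerates esters, alkenes and the vinyl iodide; the dioxolane also removes the acidity at C10 and C11a.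

Step 7
Reactants: 10 dimethyl (3S)-2-{2-[(3Z)-4-iodopent-3-en-1-yl]-1,3-dioxolan-2-yl}-3-vinylpentanedioate
Product: 11 dimethyl (3S)-4-(hydroxymethylidene)-2-{2-[(3Z)-4-iodopent-3-en-1-yl]-1,3-dioxolan-2-yl}-3-vinylpentanedioate
Conditions: LiN(i-Pr)2 (1.3 equiv), THF, −78 °C; HCO2Me, −78 → −30 °C; AcOH
Reagents that add atoms: methyl formate, COC=O
Why: Crossed Claisen formylation: kinetic deprotonation takes place at the unhindered CH2CO2Me (the other ester α-hydrogen is tertiary and flanked by the quaternary ketal carbon), and the enolate is formylated to the stable hydroxymethylene ester that provides C3.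

Step 8
Reactants: 11 dimethyl (3S)-4-(hydroxymethylidene)-2-{2-[(3Z)-4-iodopent-3-en-1-yl]-1,3-dioxolan-2-yl}-3-vinylpentanedioate
Product: 13 methyl (4S)-2-hydroxy-3-{2-[(3Z)-4-iodopent-3-en-1-yl]-1,3-dioxolan-2-yl}-4-vinyl-3,4-dihydro-2H-pyran-5-carboxylate (C2 and C3 epimers), via open-chain hydroxymethylene aldehyde 12 (not isolated)
Conditions: i-Bu2AlH (3.5 equiv), CH2Cl2, −78 °C; MeOH, aq. potassium sodium tartrate, rt
Reagents that add atoms: none
Why: Ester half-reduction with i-Bu2AlH: the first equivalent turns the acidic hydroxymethylene ester into an aluminium enolate inert to hydride, so only the remaining ester is reduced to the aldehyde level (tetrahedral aluminate chelated by the ketal oxygen), and on work-up the enol OH captures the aldehyde as the six-membered lactol, as in iridoid aglycones.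

Step 9
Reactants: 13 methyl (4S)-2-hydroxy-3-{2-[(3Z)-4-iodopent-3-en-1-yl]-1,3-dioxolan-2-yl}-4-vinyl-3,4-dihydro-2H-pyran-5-carboxylate
Product: 14 methyl (2S,3S,4S)-3-{2-[(3Z)-4-iodopent-3-en-1-yl]-1,3-dioxolan-2-yl}-2-[(4-methoxybenzyl)oxy]-4-vinyl-3,4-dihydro-2H-pyran-5-carboxylate
Conditions: 4-methoxybenzyl alcohol (5 equiv), CSA (0.2 equiv), 4 Å MS, CH2Cl2, rt, equilibrating; other isomers resubmitted
Reagents that add atoms: 4-methoxybenzyl alcohol, COc1ccc(CO)cc1
Why: Fischer-type acetalization is reversible, so C1 (anomerisation) and C11a (through the C1 oxocarbenium ion and its C1=C11a enol ether) should converge on the all-trans isomer, in which the bulky C11a substituent is anti to both neighbours and the C1 alkoxy group can sit axial (anomeric effect).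

Step 10
Reactants: 14 methyl (2S,3S,4S)-3-{2-[(3Z)-4-iodopent-3-en-1-yl]-1,3-dioxolan-2-yl}-2-[(4-methoxybenzyl)oxy]-4-vinyl-3,4-dihydro-2H-pyran-5-carboxylate
Product: 16 methyl (1S,4aS,7Z,11aS)-11,11-(ethylenedioxy)-1-[(4-methoxybenzyl)oxy]-7-methyl-1,4a,5,6,9,10,11,11a-octahydrocyclonona[c]pyran-4-carboxylate, via B-alkyl-9-BBN borane 15 (not isolated)
Conditions: 9-BBN (1.6 equiv), THF, rt; then syringe-pump addition to PdCl2(dppf) (20 mol %), AsPh3 (40 mol %), Cs2CO3 (4 equiv), DMF/THF/H2O, 2 mM, rt → 45 °C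
Reagents that add atoms: none
Why: 9-BBN hydroborates only the monosubstituted C5=C6 vinyl group, anti-Markovnikov, to give the primary borane 15, since the trisubstituted iodoalkene is too hindered and the ester-conjugated enol ether too electron-poor, and C11 is kept as the dioxolane because a 1,1-disubstituted C11 methylene would compete. Zerovalent palladium then inserts into the C7–I bond with retention, the base-activated borate transfers the primary alkyl group, and reductive elimination forms C6–C7. The closest known reaction type is the intramolecular B-alkyl Suzuki–Miyaura macrocyclisation of 9-BBN boranes with iodoalkenes, used for medium and large carbocycles. The nine-membered ring is closed at an sp3–sp2 junction by reductive elimination from a ten-membered palladacycle, under high dilution to suppress oligomerisation. No stereocentre is formed, and the Z geometry, set in the acyclic iodoalkene with iodine and C9 on the same side, is carried over unchanged. The step needs ring closure to outrun protodeboronation and β-hydride elimination, which the primary borane, the labile AsPh3 ligand and the gauche arrangement of the C4a and C11a arms in the diequatorial half-chair should secure.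

Step 11
Reactants: 16 methyl (1S,4aS,7Z,11aS)-11,11-(ethylenedioxy)-1-[(4-methoxybenzyl)oxy]-7-methyl-1,4a,5,6,9,10,11,11a-octahydrocyclonona[c]pyran-4-carboxylate
Product: 17 methyl (1S,4aS,7Z,11aS)-1-[(4-methoxybenzyl)oxy]-7-methyl-11-oxo-1,4a,5,6,9,10,11,11a-octahydrocyclonona[c]pyran-4-carboxylate
Conditions: PPTS (0.3 equiv), acetone/H2O 20:1, 45 °C
Reagents that add atoms: water, O
Why: Mild acid-catalysed ketal hydrolysis should cleave the ketone dioxolane while the glycoside-like cyclic C1 acetal (ring oxygen deactivated by the conjugated ester) and the PMB group survive, and no epoxide is present yet.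

Step 12
Reactants: 17 methyl (1S,4aS,7Z,11aS)-1-[(4-methoxybenzyl)oxy]-7-methyl-11-oxo-1,4a,5,6,9,10,11,11a-octahydrocyclonona[c]pyran-4-carboxylate
Product: 18 methyl (1S,4aS,7Z,11aR)-1-[(4-methoxybenzyl)oxy]-7-methyl-11-methylidene-1,4a,5,6,9,10,11,11a-octahydrocyclonona[c]pyran-4-carboxylate
Conditions: Zn, CH2Br2, TiCl4, THF, 0 °C (reagent preformed); then 17, CH2Cl2, 0 °C → rt
Reagents that add atoms: dibromomethane, BrCBr
Why: Takai–Lombardo methylenation is non-basic, so the enolisable β-alkoxy ketone should be converted without epimerisation at C11a or β-elimination of the ring oxygen, and esters are not attacked.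

Step 13
Reactants: 18 methyl (1S,4aS,7Z,11aR)-1-[(4-methoxybenzyl)oxy]-7-methyl-11-methylidene-1,4a,5,6,9,10,11,11a-octahydrocyclonona[c]pyran-4-carboxylate
Product: 19 methyl (1S,4aS,7S,8R,11aR)-7,8-epoxy-1-[(4-methoxybenzyl)oxy]-7-methyl-11-methylidene-1,4a,5,6,7,8,9,10,11,11a-decahydrocyclonona[c]pyran-4-carboxylate
Conditions: D-fructose-derived Shi ketone (0.3 equiv), KHSO5 (as 2KHSO5·KHSO4·K2SO4), K2CO3, Bu4NHSO4, MeCN/CH2(OMe)2/aq. Na2B4O7–Na2EDTA buffer, 0 °C
Reagents that add atoms: potassium peroxymonosulfate, [K+].[O-]S(=O)(=O)OO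
Why: Shi epoxidation: the chiral dioxirane attacks the electron-rich trisubstituted C7=C8 alkene through a spiro transition state, in the sense known for 1-phenylcyclohexene (here 7S,8R), and is expected to ignore the 1,1-disubstituted C11 methylene and the ester-deactivated enol ether.

Step 14
Reactants: 19 methyl (1S,4aS,7S,8R,11aR)-7,8-epoxy-1-[(4-methoxybenzyl)oxy]-7-methyl-11-methylidene-1,4a,5,6,7,8,9,10,11,11a-decahydrocyclonona[c]pyran-4-carboxylate
Product: 20 [(1S,4aS,7S,8R,11aR)-7,8-epoxy-1-[(4-methoxybenzyl)oxy]-7-methyl-11-methylidene-1,4a,5,6,7,8,9,10,11,11a-decahydrocyclonona[c]pyran-4-yl]methanol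
Conditions: i-Bu2AlH (2.5 equiv), CH2Cl2, −78 °C; aq. potassium sodium tartrate
Reagents that add atoms: none
Why: i-Bu2AlH reduction of the vinylogous carbonate ester to the allylic alcohol at low temperature, where the trisubstituted epoxide and the acetal should be inert.

Step 15
Reactants: 20 [(1S,4aS,7S,8R,11aR)-7,8-epoxy-1-[(4-methoxybenzyl)oxy]-7-methyl-11-methylidene-1,4a,5,6,7,8,9,10,11,11a-decahydrocyclonona[c]pyran-4-yl]methanol
Product: 21 (1S,4aS,7S,8R,11aR)-7,8-epoxy-1-[(4-methoxybenzyl)oxy]-7-methyl-11-methylidene-1,4a,5,6,7,8,9,10,11,11a-decahydrocyclonona[c]pyran-4-carbaldehyde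
Conditions: MnO2, CH2Cl2, rt
Reagents that add atoms: none
Why: MnO2 oxidises the activated allylic alcohol to the β-alkoxy enal under neutral heterogeneous conditions, which again deactivates the enol ether.

Step 16
Reactants: 21 (1S,4aS,7S,8R,11aR)-7,8-epoxy-1-[(4-methoxybenzyl)oxy]-7-methyl-11-methylidene-1,4a,5,6,7,8,9,10,11,11a-decahydrocyclonona[c]pyran-4-carbaldehyde
Product: 23 (1R,4aS,7S,8R,11aR)-7,8-epoxy-4-formyl-7-methyl-11-methylidene-1,4a,5,6,7,8,9,10,11,11a-decahydrocyclonona[c]pyran-1-yl acetate, via lactol enal 22 (not isolated)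
Conditions: DDQ (1.3 equiv), CH2Cl2/aq. KH2PO4–K2HPO4 buffer (pH 7), 0 °C; then Ac2O, pyridine, DMAP (cat.), CH2Cl2, 0 °C
Reagents that add atoms: acetic anhydride, CC(=O)OC(C)=O
Why: DDQ removes the PMB acetal by benzylic hydride abstraction under buffered neutral conditions (no acid near the epoxide), and acetylation of the lactol should give the 1,11a-trans acetate as with iridoid aglycones, because any O-acetylated ring-opened form is a vinylogous anhydride that hands acetyl back.

Step 17
Reactants: 23 (1R,4aS,7S,8R,11aR)-7,8-epoxy-4-formyl-7-methyl-11-methylidene-1,4a,5,6,7,8,9,10,11,11a-decahydrocyclonona[c]pyran-1-yl acetate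
Product: 24 (1R,4aS,7S,8R,11aR)-7,8-epoxy-4-[(1S)-1-hydroxybut-3-en-1-yl]-7-methyl-11-methylidene-1,4a,5,6,7,8,9,10,11,11a-decahydrocyclonona[c]pyran-1-yl acetate
Conditions: (−)-Ipc2B(allyl) (1.3 equiv), Et2O, −78 °C; then aq. KH2PO4–K2HPO4 buffer (pH 7), H2O2, MeOH, 0 °C
Reagents that add atoms: (−)-B-allyldiisopinocampheylborane, C=CCB([C@@H]1C[C@@H]2C[C@H]([C@H]1C)C2(C)C)[C@@H]1C[C@@H]2C[C@H]([C@H]1C)C2(C)C
Why: Brown allylboration: the allylborane adds through a closed chair transition state to the Si face of the aldehyde under reagent control, setting C12 (S) without any Lewis acid, so epoxide, anomeric acetate and enol ether should be spared.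

Step 18
Reactants: 24 (1R,4aS,7S,8R,11aR)-7,8-epoxy-4-[(1S)-1-hydroxybut-3-en-1-yl]-7-methyl-11-methylidene-1,4a,5,6,7,8,9,10,11,11a-decahydrocyclonona[c]pyran-1-yl acetate; 25 methyl methacrylate
Product: 26 methyl (2E,5S)-5-[(1R,4aS,7S,8R,11aR)-1-acetoxy-7,8-epoxy-7-methyl-11-methylidene-1,4a,5,6,7,8,9,10,11,11a-decahydrocyclonona[c]pyran-4-yl]-5-hydroxy-2-methylpent-2-enoate
Conditions: 25 (20 equiv), second-generation Hoveyda–Grubbs catalyst (10 mol %), CH2Cl2, 40 °C
Reagents that add atoms: none
Why: Olefin cross-metathesis of the monosubstituted alkene with excess methacrylate should give the E-trisubstituted enoate, while the trisubstituted enol ether and the hindered 1,1-disubstituted C11 methylene react far more slowly.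

Step 19
Reactants: 26 methyl (2E,5S)-5-[(1R,4aS,7S,8R,11aR)-1-acetoxy-7,8-epoxy-7-methyl-11-methylidene-1,4a,5,6,7,8,9,10,11,11a-decahydrocyclonona[c]pyran-4-yl]-5-hydroxy-2-methylpent-2-enoate
Product: 27 target CNP0184381.3 (1R,4aS,7S,8R,11aR,12S)
Conditions: Ac2O, pyridine, DMAP (cat.), CH2Cl2, 0 °C → rt
Reagents that add atoms: acetic anhydride, CC(=O)OC(C)=O
Why: DMAP-catalysed acetylation of the secondary allylic alcohol under basic conditions avoids ionisation of the C12–O bond, which is allylic to the enol ether.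

Compound list
1 | but-2-yn-1-ol | CC#CCO | starting material
2 | (Z)-3-iodobut-2-en-1-ol | OC/C=C(/C)I | intermediate
3 | (Z)-1-bromo-3-iodobut-2-ene | BrC/C=C(/C)I | intermediate
4 | methyl acetoacetate | CC(=O)CC(=O)OC | starting material
5 | methyl (Z)-7-iodo-3-oxooct-6-enoate | COC(=O)CC(=O)CC/C=C(/C)I | intermediate
6 | methyl but-3-enoate | C=CCC(=O)OC | starting material
7 | allyl methyl carbonate | C=CCOC(=O)OC | starting material
8 | methyl (E)-5-[(methoxycarbonyl)oxy]pent-3-enoate | COC(=O)C/C=C/COC(=O)OC | intermediate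
9 | dimethyl (3S)-2-[(4Z)-5-iodohex-4-enoyl]-3-vinylpentanedioate, C2 (= C11a) epimers | C=C[C@@H](C(C(=O)OC)C(=O)CC/C=C(/C)I)CC(=O)OC | intermediate
10 | dimethyl (3S)-2-{2-[(3Z)-4-iodopent-3-en-1-yl]-1,3-dioxolan-2-yl}-3-vinylpentanedioate, C2 epimers | C=C[C@@H](C(C(=O)OC)C1(CC/C=C(/C)I)OCCO1)CC(=O)OC | intermediate
11 | dimethyl (3S)-4-(hydroxymethylidene)-2-{2-[(3Z)-4-iodopent-3-en-1-yl]-1,3-dioxolan-2-yl}-3-vinylpentanedioate, C2 epimers | C=C[C@@H](C(C(=O)OC)C1(CC/C=C(/C)I)OCCO1)C(=CO)C(=O)OC | intermediate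
12 | methyl (3S)-2-(hydroxymethylidene)-4-{2-[(3Z)-4-iodopent-3-en-1-yl]-1,3-dioxolan-2-yl}-5-oxo-3-vinylpentanoate (open-chain aldehyde, not isolated) | C=C[C@@H](C(C=O)C1(CC/C=C(/C)I)OCCO1)C(=CO)C(=O)OC | intermediate
13 | methyl (4S)-2-hydroxy-3-{2-[(3Z)-4-iodopent-3-en-1-yl]-1,3-dioxolan-2-yl}-4-vinyl-3,4-dihydro-2H-pyran-5-carboxylate, lactol, C2 and C3 epimers | C=C[C@@H]1C(C(=O)OC)=COC(O)C1C1(OCCO1)CC/C=C(/C)I | intermediate
14 | methyl (2S,3S,4S)-3-{2-[(3Z)-4-iodopent-3-en-1-yl]-1,3-dioxolan-2-yl}-2-[(4-methoxybenzyl)oxy]-4-vinyl-3,4-dihydro-2H-pyran-5-carboxylate (all-trans; key-step precursor) | C=C[C@@H]1C(C(=O)OC)=CO[C@H](OCc2ccc(OC)cc2)[C@H]1C1(OCCO1)CC/C=C(/C)I | intermediate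
15 | B-alkyl-9-BBN adduct of 14 at C6 (not isolated) | B1(CC[C@@H]2C(C(=O)OC)=CO[C@H](OCc3ccc(OC)cc3)[C@H]2C2(OCCO2)CC/C=C(/C)I)C2CCCC1CCC2 | intermediate
16 | methyl (1S,4aS,7Z,11aS)-11,11-(ethylenedioxy)-1-[(4-methoxybenzyl)oxy]-7-methyl-1,4a,5,6,9,10,11,11a-octahydrocyclonona[c]pyran-4-carboxylate (key-step product) | C12(OCCO1)CC/C=C(C)\CC[C@@H]3C(C(=O)OC)=CO[C@H](OCc4ccc(OC)cc4)[C@@H]23 | intermediate
17 | methyl (1S,4aS,7Z,11aS)-1-[(4-methoxybenzyl)oxy]-7-methyl-11-oxo-1,4a,5,6,9,10,11,11a-octahydrocyclonona[c]pyran-4-carboxylate | O=C1CC/C=C(C)\CC[C@@H]2C(C(=O)OC)=CO[C@H](OCc3ccc(OC)cc3)[C@@H]12 | intermediate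
18 | methyl (1S,4aS,7Z,11aR)-1-[(4-methoxybenzyl)oxy]-7-methyl-11-methylidene-1,4a,5,6,9,10,11,11a-octahydrocyclonona[c]pyran-4-carboxylate | C=C1CC/C=C(C)\CC[C@@H]2C(C(=O)OC)=CO[C@H](OCc3ccc(OC)cc3)[C@@H]12 | intermediate
19 | methyl (1S,4aS,7S,8R,11aR)-7,8-epoxy-1-[(4-methoxybenzyl)oxy]-7-methyl-11-methylidene-1,4a,5,6,7,8,9,10,11,11a-decahydrocyclonona[c]pyran-4-carboxylate | C=C1CC[C@H]2O[C@@]2(C)CC[C@@H]2C(C(=O)OC)=CO[C@H](OCc3ccc(OC)cc3)[C@@H]12 | intermediate
20 | [(1S,4aS,7S,8R,11aR)-7,8-epoxy-1-[(4-methoxybenzyl)oxy]-7-methyl-11-methylidene-1,4a,5,6,7,8,9,10,11,11a-decahydrocyclonona[c]pyran-4-yl]methanol | C=C1CC[C@H]2O[C@@]2(C)CC[C@@H]2C(CO)=CO[C@H](OCc3ccc(OC)cc3)[C@@H]12 | intermediate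
21 | (1S,4aS,7S,8R,11aR)-7,8-epoxy-1-[(4-methoxybenzyl)oxy]-7-methyl-11-methylidene-1,4a,5,6,7,8,9,10,11,11a-decahydrocyclonona[c]pyran-4-carbaldehyde | C=C1CC[C@H]2O[C@@]2(C)CC[C@@H]2C(C=O)=CO[C@H](OCc3ccc(OC)cc3)[C@@H]12 | intermediate
22 | (4aS,7S,8R,11aR)-7,8-epoxy-1-hydroxy-7-methyl-11-methylidene-1,4a,5,6,7,8,9,10,11,11a-decahydrocyclonona[c]pyran-4-carbaldehyde (lactol, C1 anomers, not isolated) | C=C1CC[C@H]2O[C@@]2(C)CC[C@@H]2C(C=O)=COC(O)[C@@H]12 | intermediate
23 | (1R,4aS,7S,8R,11aR)-7,8-epoxy-4-formyl-7-methyl-11-methylidene-1,4a,5,6,7,8,9,10,11,11a-decahydrocyclonona[c]pyran-1-yl acetate | C=C1CC[C@H]2O[C@@]2(C)CC[C@@H]2C(C=O)=CO[C@H](OC(C)=O)[C@@H]12 | intermediate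
24 | (1R,4aS,7S,8R,11aR)-7,8-epoxy-4-[(1S)-1-hydroxybut-3-en-1-yl]-7-methyl-11-methylidene-1,4a,5,6,7,8,9,10,11,11a-decahydrocyclonona[c]pyran-1-yl acetate | C=C1CC[C@H]2O[C@@]2(C)CC[C@@H]2C([C@H](CC=C)O)=CO[C@H](OC(C)=O)[C@@H]12 | intermediate
25 | methyl methacrylate | C=C(C)C(=O)OC | starting material
26 | methyl (2E,5S)-5-[(1R,4aS,7S,8R,11aR)-1-acetoxy-7,8-epoxy-7-methyl-11-methylidene-1,4a,5,6,7,8,9,10,11,11a-decahydrocyclonona[c]pyran-4-yl]-5-hydroxy-2-methylpent-2-enoate | C=C1CC[C@H]2O[C@@]2(C)CC[C@@H]2C([C@H](C/C=C(\C)C(=O)OC)O)=CO[C@H](OC(C)=O)[C@@H]12 | intermediate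
27 | CNP0184381.3, (1R,4aS,7S,8R,11aR,12S)-1,12-diacetate | C=C1CC[C@H]2O[C@@]2(C)CC[C@@H]2C([C@H](C/C=C(\C)C(=O)OC)OC(C)=O)=CO[C@H](OC(C)=O)[C@@H]12 | target

Total step count: 19. Longest linear sequence: 18 (steps 1–3 and 5–19; step 4 is a one-step side branch to 8).

Steps most likely to fail

Step 9. Convergence at C11a may be incomplete, either because equilibration through the oxocarbenium/enol ether manifold is slow or because prolonged acid starts to erode the dioxolane. Fallback: the acetal is formed under brief, non-equilibrating conditions and the all-trans isomer 14 is separated from its 1,11a-bis-epimer F1 (C11a substituent cis to the vinyl group). F1 is taken separately through the conditions of steps 10 and 11 to the cis-fused bicycle F2 and the cis-fused ketone F3. In F3, C11a is α to the C11 ketone and would be equilibrated with DBU in CH2Cl2: enolisation inverts C11a, and reversible β-elimination and oxa-Michael re-addition of the ring oxygen resets C1. This should deliver the trans-fused ketone 17, where the route is rejoined.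

Step 10. The borane may undergo protodeboronation or β-hydride elimination faster than transmetalation, or couple intermolecularly to oligomers. Fallback with the same C6–C7 bond but a zinc nucleophile: 14 is hydroborated with 9-BBN and oxidised (NaBO3·4H2O) to the primary alcohol F4, which is converted with I2, PPh3 and imidazole into the primary iodide F5. Zinc insertion (Zn, LiCl, THF, rt), selective for the alkyl iodide over the alkenyl iodide, gives the alkylzinc iodide F6, which is not isolated. Slow addition of F6 to Pd(PPh3)4 in THF/NMP at high dilution (intramolecular Negishi coupling, retention at the iodoalkene) should close the ring to 16.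

Step 13. Facial selectivity may be poor if the conformation of the Z-cyclononene overrides the chiral dioxirane, and some oxidation of the C11 methylene may occur. Fallback through a halohydrin, starting from 16, where C7=C8 is the only electron-rich alkene: NBS in aqueous THF gives the bromohydrin F7 (water opens the bromonium ion anti at tertiary C7). K2CO3 in MeOH then closes it to the epoxide F8, whose oxygen lies on the face opposite to the one the electrophile attacked, complementary to direct substrate-controlled epoxidation. PPTS in wet acetone, kept short, gives the epoxy ketone F9, and methylenation under the conditions of step 12 at −20 °C returns to 19.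

Further compounds
F1 | step 9 | 1,11a-bis-epimer of 14 (C11a substituent cis to the C4a vinyl group, C1 alkoxy trans to it) | C=C[C@@H]1C(C(=O)OC)=CO[C@@H](OCc2ccc(OC)cc2)[C@@H]1C1(OCCO1)CC/C=C(/C)I
F2 | step 9 | cis-fused bicycle, 1,11a-bis-epimer of 16 | C12(OCCO1)CC/C=C(C)\CC[C@@H]3C(C(=O)OC)=CO[C@@H](OCc4ccc(OC)cc4)[C@H]23
F3 | step 9 | cis-fused C11 ketone, 1,11a-bis-epimer of 17 | O=C1CC/C=C(C)\CC[C@@H]2C(C(=O)OC)=CO[C@@H](OCc3ccc(OC)cc3)[C@H]12
F4 | step 10 | primary alcohol from hydroboration–oxidation of 14 (C6–OH) | OCC[C@@H]1C(C(=O)OC)=CO[C@H](OCc2ccc(OC)cc2)[C@H]1C1(OCCO1)CC/C=C(/C)I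
F5 | step 10 | primary iodide (C6–I) | ICC[C@@H]1C(C(=O)OC)=CO[C@H](OCc2ccc(OC)cc2)[C@H]1C1(OCCO1)CC/C=C(/C)I
F6 | step 10 | alkylzinc iodide (C6–ZnI), not isolated | I[Zn]CC[C@@H]1C(C(=O)OC)=CO[C@H](OCc2ccc(OC)cc2)[C@H]1C1(OCCO1)CC/C=C(/C)I
F7 | step 13 | bromohydrin of 16 (C7–OH, C8–Br) | C12(OCCO1)CC[C@H](Br)[C@](O)(C)CC[C@@H]3C(C(=O)OC)=CO[C@H](OCc4ccc(OC)cc4)[C@@H]23
F8 | step 13 | (7S,8R)-7,8-epoxide of 16 | C12(OCCO1)CC[C@H]3O[C@@]3(C)CC[C@@H]4C(C(=O)OC)=CO[C@H](OCc5ccc(OC)cc5)[C@@H]24
F9 | step 13 | (7S,8R)-7,8-epoxy C11 ketone | O=C1CC[C@H]2O[C@@]2(C)CC[C@@H]2C(C(=O)OC)=CO[C@H](OCc3ccc(OC)cc3)[C@@H]12
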